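In this stirred vessel D stays a small standing amount while E grows, and X lost matches D plus E gained, so I read D as the way to E.

| flask | X | Z | Q | L | temperature | remark | time |
|---|---|---|---|---|---|---|---|
| summer | 0.087 M | 0.0914 M | 0.087 M | 44 µM | 35 °C | run made earlier |  |
| spring | 0.087 M | 0.0914 M | 0.043 M | 44 µM | 46 °C | run made earlier |  |
| dusk | 0.087 M | 0.0914 M | 0.065 M | 44 µM | 35 °C | run made earlier |  |
| midnight | 0.087 M | 0.0914 M | 0.087 M | 88 µM | 46 °C | run made earlier |  |
| Wednesday's | 0.087 M | 0.0914 M | 0.0870 M | 44 µM | 40 °C | everything together at the start | 25 h |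
| Friday's | 0.087 M | 0.0914 M | 0.0870 M | 44 µM |  | everything together at the start at 0 °C, warmed to 40 °C at 20 h | 25 h |
| Monday's | 0.087 M | 0.0914 M | 0.0870 M (fed, over 20 h) | 44 µM | 40 °C | all else is in the flask from the start; the feed brings no volume worth counting | 25 h |
| Sunday's | 0.087 M (fed, over 20 h) | 0.0914 M | 0.0870 M | 44 µM |  | the addition at 0 °C, then warmed to 40 °C; the feed brings no volume worth counting | 25 h |

| run | time / h | D / % | E / % | X / % |
|---|---|---|---|---|
| summer | 3.00 | 3.6 | 1.9 | 91.0 |
| summer | 8.00 | 5.5 | 8.3 | 85.7 |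
| summer | 15.0 | 5.0 | 17.7 | 77.3 |
| summer | 25.0 | 3.7 | 26.2 | 69.4 |
| spring | 6.00 | 4.7 | 14.3 | 79.9 |
| spring | 12.0 | 2.9 | 25.3 | 70.3 |
| spring | 20.0 | 2.2 | 33.5 | 61.0 |
| spring | 25.0 | 3.6 | 36.4 | 59.6 |
| dusk | 3.00 | 6.1 | 1.9 | 93.5 |
| dusk | 8.00 | 6.0 | 8.7 | 84.5 |
| dusk | 15.0 | 6.4 | 18.8 | 76.0 |
| dusk | 25.0 | 5.1 | 25.5 | 69.5 |
| midnight | 2.00 | 5.2 | 6.9 | 85.2 |
| midnight | 5.00 | 6.3 | 19.9 | 74.4 |
| midnight | 10.0 | 5.5 | 31.2 | 62.7 |
| midnight | 25.0 | 2.3 | 40.5 | 57.7 |

(standard deviation of a reading: 1 percentage point)

- the numbers in the tables scatter with a standard deviation of 1 percentage point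

1. the best flask by share of D in D plus E; "all alike" if 1.5 percentage points covers them all (Wednesday's / Friday's / Monday's / Sunday's / all alike)
2. share of D in D plus E at the end, Wednesday's
3. share of D in D plus E at the end, Friday's
4. share of D in D plus E at the end, Monday's
5. share of D in D plus E at the end, Sunday's

I work with two times, the lifetime of D and the time the vessel spends warm. I read the first as the hourly gain of E over the D standing. The summer run, between 8.00 h and 15.0 h at 35 °C, gives 0.256 /h. The dusk run, with 0.065 M of Q against 0.087 M, reads 0.233 /h, so I keep Q out of it. The midnight run at 46 °C, which also holds 88 µM of L against 44 µM in the summer run, gives 0.754 /h between 2.00 h and 5.00 h. Two settings differ between these runs, and I assign the change to temperature as an assumption.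

Between those readings, 0.418 /h at 40 °C makes the lifetime of D at that temperature 2.39 h. While D stands level, E over D equals warm time over lifetime, a Damköhler number I call the count, and the share of D is one over one plus the count. The rate of making D cancels. At 0 °C the same line, carried beyond the readings, gives an estimated lifetime of 122 h, longer than the cold 20 h, so I leave the cold hours out of the count.

Friday's and Sunday's stay warm 5.00 h, which gives me 32.4 % for each, and I can't separate them. Wednesday's and Monday's stay warm 25 h, which gives me 8.73 %.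

The forecast gives 10 %, 39 %, 11 % and 42 % in the order asked, and names Sunday's: “Sunday's lower X during the cold stage means less carried over”. Its figure for Friday's stands above mine, and so does its figure for Wednesday's.

The flasks give 10.6 % for Wednesday's, 33.0 % for Friday's, 10.7 % for Monday's and 35.7 % for Sunday's, so Sunday's is best.

    X + Z + L → L + D (k = 132 /M²/min, Ea = 49.0 kJ/mol)
    Q + Z + L → L + G (k = 132 /M²/min, Ea = 53.0 kJ/mol)
    Z → J (k = 1.41 × 10⁻⁴ /min, Ea = 119 kJ/mol)
    D ⇌ E (K = 12.8, k = 0.00759 /min, Ea = 87.0 kJ/mol, ΔH = 15.0 kJ/mol)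
    (constants at 40 °C)

At 20.0 h Friday's holds D at 3.71 % and E at 0.130 %. For a further flask, like Wednesday's but with 0.37 M of Z, I reckon the same count of 10.5, which again puts the share at 8.73 %. That flask gives 9.24 %, with D at 8.04 % of the X charged.

(The readings are simulated for substances that don't exist, noise included.)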